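The data are simulated with made-up constants.

The early minutes of the earlier runs are what you have for judging how much L forms when E or X goes in slowly.

| setting | violet | grey | green | birch | larch | cedar | alder |
|---|---|---|---|---|---|---|---|
| X | 0.023 M | 0.023 M | 0.023 M | 0.023 M | 0.023 M (fed, over 8.0 min) | 0.023 M | 0.023 M |
| E | 0.0207 M | 0.0207 M | 0.0207 M | 0.0207 M (in portions, 2, over 8.0 min) | 0.0207 M | 0.0207 M | 0.0207 M (fed, over 8.0 min) |
| G | 2.3 mM | 3.2 mM | 5.1 mM | 2.3 mM | 2.3 mM | 2.3 mM | 2.3 mM |
| remark | run made earlier | run made earlier | run made earlier | first portion at the start, last at 8.0 min | all else is in the flask from the start; the feed brings no volume worth counting | everything together at the start | all else is in the flask from the start; the feed brings no volume worth counting |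
| time |  |  |  | 20 min | 20 min | 20 min | 20 min |

| violet: time / min | violet: L / % | grey: time / min | grey: L / % | green: time / min | green: L / % |
|---|---|---|---|---|---|
| 2.50 | 31.9 | 1.50 | 32.0 | 4.00 | 69.1 |
| 5.00 | 43.0 | 3.00 | 45.3 | 8.00 | 80.6 |
| 8.00 | 49.2 | 6.00 | 58.5 | 12.0 | 84.8 |
| 10.0 | 50.8 | 10.0 | 66.0 | 15.0 | 84.8 |
| 12.0 | 51.7 | 20.0 | 73.0 | 20.0 | 85.3 |

(standard deviation of a reading: 0.3 percentage points)

1. the flask that comes out highest in amount of L, in percent of the X charged, or "all alike" when all lie within 1.5 percentage points (birch / larch / cedar / alder / all alike)
2. L at the end, in percent of the X charged, birch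
3. L at the end, in percent of the X charged, larch
4. L at the end, in percent of the X charged, cedar
5. L at the end, in percent of the X charged, alder

- the analysis behind the earlier runs scatters by 0.3 percentage points, standard deviation

Count E as a fraction of the X charge, so the charge is 0.900. In violet, L rises at 0.172 /min per unit of standing E up to 2.50 min, and at 0.0845 /min in the interval up to 5.00 min. I read that drop as working G decaying at 0.285 /min. My bet is that X takes G by the clock, pseudo-first-order while X stays near its charge, because green reached 3.85 turnovers per G against violet's 5.17, with 4.7 percentage points of E unspent. Dividing by the roughly 68 points of X not yet in L at 2.50 min gives a loss of 0.419 /min at full X. The coefficient at the start is 0.246 /min. Their ratio is the lifetime yield, the L, as a fraction of the X charge, that 2.3 mM of G makes before it is lost, per unit of the ratio of standing E to standing X: 0.588.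

For all four flasks to agree, each would have to hold the same ratio of E to X during G's lifetime of 2.39 min at full X. In cedar X and E each lose what L gains, so I take the ratio as 0.900, and my reckoning gives 52.9%. Birch starts with one portion, a ratio of 0.450, and its last portion comes at 8.0 min, later than that lifetime, which gives 26.5%. Alder's feed of 0.113 /min brings 0.269 of E in one lifetime, beside X near its charge, which gives 15.8%. Larch feeds X at 0.125 /min, slower than the 0.221 /min at which L can start to form, so I expect X to stay low, G to last, and L to climb towards the 90.0% allowed by E, the limiting reagent.

The forecast says all alike: 52.2% for birch, 52.7% for larch, 53% for cedar and 52.5% for alder. Its ground is “Loss per turnover therefore shouldn't depend on the addition mode.” We agree on cedar and part on the others.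

The flasks give 25.4% in birch, 84.8% in larch, 54.3% in cedar and 15.0% in alder, so larch comes out highest.

    X + E + G → L + G, rate k1*[X]*[E]*[G]/(1 + ([X]/sat1)) (0.440 mM, k = 4700 /M²/s)
    X + G → Q (k = 0.340 /M/s)

At 8.00 min, Q holds 96.0% of the catalyst in alder and 28.8% in larch. The neighbour is alder with 0.035 M of E. Its feed is 0.190 /min, so one lifetime brings 0.454 of E, and the lifetime yield gives 26.7%. That flask gives 27.9%.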